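**Retrosynthetic overview**

- The strategy rests on the quinone ring C1(=O)–C2(OH)=C3H–C4(=O): four carbons with oxygen at C1, C2 and C4, fused at C4a/C8a to a benzo ring whose C5 oxygen blocks one ortho position. C4 is taken from a carbene carbon, C3/C2 from ethoxyacetylene and C1 from CO.
- Target 31 is traced back (BCl3 ether cleavage, ethoxyquinone hydrolysis, pyranone from a dioxinone, CAN oxidation) to the 2-ethoxy-1,4,5-trimethoxynaphthalene 20, the O-methyl ether of naphthol 19.
- Naphthol 19 comes from carbene complex 16 and ethoxyacetylene 17 by chromium-mediated benzannulation, which forms C4–C3, C2–C1 and C1–C8a.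
- Complex 16 comes from aryl bromide 12 (Br/Li exchange, Cr(CO)6, MeOTf). Bromide 12 comes from opening lactone 6 (made from 2-bromo-5-methylphenol) with aryllithium 10 (made from orcinol).
- Ring order: both benzenoid rings are bought; a temporary isochromanone ring (step 4), then the quinone ring (step 10), then the pyranone ring (step 18).

Key step: step 10

**Remarks**

- The target has no stereocentre, so no enantiocontrol is needed. The only stereocentre on the way (the carbinol of 25 and 26) is formed as a racemate and is removed by oxidation in step 17.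
- Naphthalene positions are numbered as in the target (C1–C4 quinone ring, C5 oxygen, C6 aroyl, C7 side chain).
- Assumption: hydroxy ketone 11 may equilibrate with its cyclic hemiketal; silylation of the primary alcohol in step 8 is taken to trap the open form.

**Route**

Step 1
Reactants: 1 2-bromo-5-methylphenol
Product: 2 3-bromo-2-hydroxy-6-methylbenzaldehyde
Conditions: MgCl2, Et3N, (CH2O)n, THF, reflux; aq. HCl
Reagents that add atoms: paraformaldehyde (as formaldehyde), C=O
Why: The magnesium-phenoxide-directed ortho-formylation (Casnati–Skattebøl) is specific for positions ortho to the hydroxyl, and with C2 blocked by bromine only the position between OH and CH3 is open.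

Step 2
Reactants: 2 3-bromo-2-hydroxy-6-methylbenzaldehyde
Product: 3 3-bromo-2-hydroxy-6-methylbenzoic acid
Conditions: NaClO2, NaH2PO4, 2-methyl-2-butene, t-BuOH/H2O, rt
Reagents that add atoms: sodium chlorite, [Na+].[O-]Cl=O
Why: The Lindgren–Pinnick chlorite oxidation converts the aldehyde to the acid without touching the aryl bromide, and the alkene scavenger removes HOCl before it can chlorinate the phenol ring.

Step 3
Reactants: 3 3-bromo-2-hydroxy-6-methylbenzoic acid
Product: 4 methyl 3-bromo-2-methoxy-6-methylbenzoate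
Conditions: MeI (excess), K2CO3, DMF, 40 °C
Reagents that add atoms: iodomethane, CI
Why: SN2 alkylation of the carboxylate and of the phenoxide (Williamson type) installs the ester and the aryl methyl ether in one operation.

Step 4
Reactants: 4 methyl 3-bromo-2-methoxy-6-methylbenzoate
Product: 6 7-bromo-8-methoxy-3,4-dihydro-1H-isochromen-1-one, via hydroxy ester 5 (not isolated)
Conditions: LDA, THF, −78 °C; CH2O (g), −78 → 0 °C; 2 M HCl
Reagents that add atoms: formaldehyde, C=O
Why: Lateral lithiation of the ortho-toluate (benzylic deprotonation, faster than metalation next to bromine) followed by hydroxymethylation gives an alkoxide that lactonises onto the flanking ester, whose two ortho substituents suppress self-condensation.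

Step 5
Reactants: 7 orcinol (5-methylbenzene-1,3-diol)
Product: 8 1,3-bis(benzyloxy)-5-methylbenzene
Conditions: BnBr, K2CO3, DMF, rt
Reagents that add atoms: benzyl bromide, BrCc1ccccc1
Why: Williamson etherification of both phenols gives ethers that survive organolithium, chromium and Ce(IV) chemistry and are cleaved by BCl3 at the end.

Step 6
Reactants: 8 1,3-bis(benzyloxy)-5-methylbenzene
Product: 9 1,5-bis(benzyloxy)-2-bromo-3-methylbenzene
Conditions: NBS, MeCN, 0 °C
Reagents that add atoms: N-bromosuccinimide, O=C1CCC(=O)N1Br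
Why: Electrophilic aromatic bromination should go to the position between CH3 and OBn, which is para to the second OBn and less hindered than the position flanked by both OBn groups.

Step 7
Reactants: 9 1,5-bis(benzyloxy)-2-bromo-3-methylbenzene; 6 7-bromo-8-methoxy-3,4-dihydro-1H-isochromen-1-one
Product: 11 [2,4-bis(benzyloxy)-6-methylphenyl][3-bromo-6-(2-hydroxyethyl)-2-methoxyphenyl]methanone, via aryllithium 10 (not isolated)
Conditions: 9, n-BuLi, THF, −78 °C; then 6, −78 → −20 °C; aq. NH4Cl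
Reagents that add atoms: none
Why: Bromine–lithium exchange followed by nucleophilic acyl substitution on the lactone gives the diaryl ketone and frees the hydroxyethyl chain, and a second addition is not expected because the ketone carries four ortho substituents and is masked as its alkoxide adduct until work-up.

Step 8
Reactants: 11 [2,4-bis(benzyloxy)-6-methylphenyl][3-bromo-6-(2-hydroxyethyl)-2-methoxyphenyl]methanone
Product: 12 [2,4-bis(benzyloxy)-6-methylphenyl][3-bromo-6-(2-(tert-butyldimethylsilyloxy)ethyl)-2-methoxyphenyl]methanone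
Conditions: TBSCl, imidazole, DMF, rt
Reagents that add atoms: tert-butyldimethylsilyl chloride, CC(C)(C)[Si](C)(C)Cl
Why: Imidazole-promoted silylation of the primary alcohol gives an ether that tolerates butyllithium, the carbene complex and the benzannulation.

Step 9
Reactants: 12 [2,4-bis(benzyloxy)-6-methylphenyl][3-bromo-6-(2-(tert-butyldimethylsilyloxy)ethyl)-2-methoxyphenyl]methanone; 13 chromium hexacarbonyl
Product: 16 pentacarbonyl{methoxy[3-(2,4-bis(benzyloxy)-6-methylbenzoyl)-4-(2-(tert-butyldimethylsilyloxy)ethyl)-2-methoxyphenyl]methylidene}chromium, via aryllithium 14 (not isolated), via lithium acylchromate 15 (not isolated)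
Conditions: n-BuLi, THF/Et2O, −100 °C; Cr(CO)6, −78 → 0 °C; evaporate; MeOTf, CH2Cl2, 0 °C → rt
Reagents that add atoms: methyl trifluoromethanesulfonate, COS(=O)(=O)C(F)(F)F
Why: In this Fischer carbene synthesis the bromine–lithium exchange at −100 °C should outrun attack on the tetra-ortho-substituted diaryl ketone, the aryllithium adds to a CO ligand, and the acylchromate oxygen is methylated by the hard electrophile MeOTf.

Step 10
Reactants: 16 pentacarbonyl{methoxy[3-(2,4-bis(benzyloxy)-6-methylbenzoyl)-4-(2-(tert-butyldimethylsilyloxy)ethyl)-2-methoxyphenyl]methylidene}chromium; 17 ethoxyacetylene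
Product: 19 [2,4-bis(benzyloxy)-6-methylphenyl][7-(2-(tert-butyldimethylsilyloxy)ethyl)-2-ethoxy-1-hydroxy-4,5-dimethoxynaphthalen-6-yl]methanone, via tricarbonylchromium naphthol complex 18 (not isolated)
Conditions: 17 (3 equiv), THF (0.5 M), 55 °C, sealed tube, Ar; then air, Et2O, rt
Reagents that add atoms: none
Why: Proposed new method: loss of one cis-CO from 16 opens a site for ethoxyacetylene, whose nucleophilic CH carbon bonds to the electrophilic carbene carbon (C4–C3) so that the new carbene carbon carries OEt, CO insertion at that carbon gives a vinylketene (C2–C1), and ring closure of the ketene carbon onto the free ortho carbon (C1–C8a) with tautomerisation gives the chromium-bound naphthol 18, which air releases as 19. The closest known reaction type is the Dötz benzannulation of aryl(alkoxy)carbene chromium complexes with terminal alkynes, whereas an alkoxyalkyne partner and a carbene arene carrying a diaryl ketone have not been shown. The one new ring (C1–C2–C3–C4–C4a–C8a) is closed by 6π-electrocyclisation of the dienylketene. No stereocentre is formed. Two selectivities are needed: the alkyne orientation, which the polarisation of the ynol ether and the smaller size of H against OEt both set so that OEt sits next to the CO-derived C1, and the site of closure, which is fixed because C5 carries OMe and only C8a is free. The main risk is that the OEt-stabilised vinylcarbene does not take up CO, which excess alkyne at high concentration in a donor solvent is meant to counter.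

Step 11
Reactants: 19 [2,4-bis(benzyloxy)-6-methylphenyl][7-(2-(tert-butyldimethylsilyloxy)ethyl)-2-ethoxy-1-hydroxy-4,5-dimethoxynaphthalen-6-yl]methanone
Product: 20 [2,4-bis(benzyloxy)-6-methylphenyl][7-(2-(tert-butyldimethylsilyloxy)ethyl)-2-ethoxy-1,4,5-trimethoxynaphthalen-6-yl]methanone
Conditions: MeI, K2CO3, DMF (degassed), rt, Ar
Reagents that add atoms: iodomethane, CI
Why: O-Alkylation of the naphthoxide under argon (Williamson type) caps the air-sensitive hydroquinone monoether as a 1,4-dimethyl ether that can be carried through the side-chain work.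

Step 12
Reactants: 20 [2,4-bis(benzyloxy)-6-methylphenyl][7-(2-(tert-butyldimethylsilyloxy)ethyl)-2-ethoxy-1,4,5-trimethoxynaphthalen-6-yl]methanone
Product: 21 [2,4-bis(benzyloxy)-6-methylphenyl][2-ethoxy-7-(2-hydroxyethyl)-1,4,5-trimethoxynaphthalen-6-yl]methanone
Conditions: TBAF, THF, 0 °C → rt; aq. NH4Cl
Reagents that add atoms: none
Why: Fluoride-induced desilylation frees the primary alcohol and leaves the aryl ethers and the ketone untouched.

Step 13
Reactants: 21 [2,4-bis(benzyloxy)-6-methylphenyl][2-ethoxy-7-(2-hydroxyethyl)-1,4,5-trimethoxynaphthalen-6-yl]methanone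
Product: 22 [2,4-bis(benzyloxy)-6-methylphenyl][2-ethoxy-1,4,5-trimethoxy-7-(2-oxoethyl)naphthalen-6-yl]methanone
Conditions: Dess–Martin periodinane, CH2Cl2, 0 °C → rt; used crude
Reagents that add atoms: none
Why: The Dess–Martin oxidation stops at the arylacetaldehyde and does not oxidise the electron-rich tetraalkoxynaphthalene.

Step 14
Reactants: 23 2,2,6-trimethyl-4H-1,3-dioxin-4-one
Product: 24 2,2-dimethyl-4-methylidene-6-(trimethylsilyloxy)-4H-1,3-dioxine
Conditions: LDA, THF, −78 °C; TMSCl, −78 °C → rt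
Reagents that add atoms: chlorotrimethylsilane, C[Si](C)(C)Cl
Why: γ-Deprotonation of the dioxinone and O-silylation of the dienolate give the silyl dienol ether that serves as an acetoacetate dianion equivalent.

Step 15
Reactants: 22 [2,4-bis(benzyloxy)-6-methylphenyl][2-ethoxy-1,4,5-trimethoxy-7-(2-oxoethyl)naphthalen-6-yl]methanone; 24 2,2-dimethyl-4-methylidene-6-(trimethylsilyloxy)-4H-1,3-dioxine
Product: 25 6-{3-[6-(2,4-bis(benzyloxy)-6-methylbenzoyl)-2-ethoxy-1,4,5-trimethoxynaphthalen-7-yl]-2-hydroxypropyl}-2,2-dimethyl-4H-1,3-dioxin-4-one (racemic)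
Conditions: BF3·OEt2, CH2Cl2, −78 °C; aq. work-up
Reagents that add atoms: none
Why: In this vinylogous Mukaiyama aldol addition the γ-carbon of the silyl dienol ether attacks the BF3-activated aldehyde under non-basic conditions that avoid enolisation of the arylacetaldehyde, and the new carbinol centre is formed without control as a racemate because it is oxidised away in step 17.

Step 16
Reactants: 25 6-{3-[6-(2,4-bis(benzyloxy)-6-methylbenzoyl)-2-ethoxy-1,4,5-trimethoxynaphthalen-7-yl]-2-hydroxypropyl}-2,2-dimethyl-4H-1,3-dioxin-4-one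
Product: 26 6-[2,4-bis(benzyloxy)-6-methylbenzoyl]-7-[3-(2,2-dimethyl-4-oxo-4H-1,3-dioxin-6-yl)-2-hydroxypropyl]-2-ethoxy-5-methoxynaphthalene-1,4-dione (racemic)
Conditions: CAN, MeCN/H2O, 0 °C
Reagents that add atoms: water, O
Why: Oxidative demethylation by Ce(IV) converts the 1,4-dimethoxy ring, the most electron-rich part of the molecule, into the para-quinone with retention of the C2 ethoxy and C5 methoxy groups, and it is placed before the pyranone is unveiled so that no free 4-hydroxypyranone is exposed to the oxidant.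

Step 17
Reactants: 26 6-[2,4-bis(benzyloxy)-6-methylbenzoyl]-7-[3-(2,2-dimethyl-4-oxo-4H-1,3-dioxin-6-yl)-2-hydroxypropyl]-2-ethoxy-5-methoxynaphthalene-1,4-dione
Product: 27 6-[2,4-bis(benzyloxy)-6-methylbenzoyl]-7-[3-(2,2-dimethyl-4-oxo-4H-1,3-dioxin-6-yl)-2-oxopropyl]-2-ethoxy-5-methoxynaphthalene-1,4-dione
Conditions: Dess–Martin periodinane, CH2Cl2, rt
Reagents that add atoms: none
Why: The Dess–Martin oxidation of the secondary alcohol gives the keto-dioxinone and removes the only stereocentre, and the quinone and dioxinone are inert to the reagent.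

Step 18
Reactants: 27 6-[2,4-bis(benzyloxy)-6-methylbenzoyl]-7-[3-(2,2-dimethyl-4-oxo-4H-1,3-dioxin-6-yl)-2-oxopropyl]-2-ethoxy-5-methoxynaphthalene-1,4-dione
Product: 29 6-[2,4-bis(benzyloxy)-6-methylbenzoyl]-2-ethoxy-7-[(4-hydroxy-2-oxo-2H-pyran-6-yl)methyl]-5-methoxynaphthalene-1,4-dione, via acylketene 28 (not isolated)
Conditions: PhMe (0.01 M), 110 °C
Reagents that add atoms: none
Why: Thermal retro-[4+2] fragmentation of the dioxinone expels acetone, and the acylketene is trapped by the enol oxygen of the side-chain ketone to close the 4-hydroxy-2-pyranone under neutral conditions that avoid aldol attack of the triketide on the diaryl ketone.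

Step 19
Reactants: 29 6-[2,4-bis(benzyloxy)-6-methylbenzoyl]-2-ethoxy-7-[(4-hydroxy-2-oxo-2H-pyran-6-yl)methyl]-5-methoxynaphthalene-1,4-dione
Product: 30 6-[2,4-bis(benzyloxy)-6-methylbenzoyl]-2-hydroxy-7-[(4-hydroxy-2-oxo-2H-pyran-6-yl)methyl]-5-methoxynaphthalene-1,4-dione
Conditions: LiOH, THF/H2O, 0 °C → rt; 1 M HCl
Reagents that add atoms: lithium hydroxide, [Li+].[OH-]
Why: Addition–elimination of hydroxide at C2 of the vinylogous ester replaces OEt by OH, while the pyranone is held as its unreactive anion at this temperature.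

Step 20
Reactants: 30 6-[2,4-bis(benzyloxy)-6-methylbenzoyl]-2-hydroxy-7-[(4-hydroxy-2-oxo-2H-pyran-6-yl)methyl]-5-methoxynaphthalene-1,4-dione
Product: 31 6-(2,4-dihydroxy-6-methylbenzoyl)-2,5-dihydroxy-7-[(4-hydroxy-2-oxo-2H-pyran-6-yl)methyl]naphthalene-1,4-dione (CNP0158797.0)
Conditions: BCl3, pentamethylbenzene, CH2Cl2, −78 → 0 °C → rt; MeOH then H2O
Reagents that add atoms: none
Why: Lewis-acid ether cleavage by BCl3 removes both benzyl groups (pentamethylbenzene traps the benzyl cation) and the C5 methyl group, whose cleavage is assisted by chelation to the peri C4 carbonyl, and the borate chelates are hydrolysed on work-up.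

**Compound list**

1 | 2-bromo-5-methylphenol | Cc1ccc(Br)c(O)c1 | starting material
2 | 3-bromo-2-hydroxy-6-methylbenzaldehyde | Cc1ccc(Br)c(O)c1C=O | intermediate
3 | 3-bromo-2-hydroxy-6-methylbenzoic acid | Cc1ccc(Br)c(O)c1C(=O)O | intermediate
4 | methyl 3-bromo-2-methoxy-6-methylbenzoate | Cc1ccc(Br)c(OC)c1C(=O)OC | intermediate
5 | methyl 3-bromo-6-(2-hydroxyethyl)-2-methoxybenzoate (formed as its lithium alkoxide) | OCCc1ccc(Br)c(OC)c1C(=O)OC | intermediate
6 | 7-bromo-8-methoxy-3,4-dihydro-1H-isochromen-1-one | COc1c(Br)ccc2CCOC(=O)c12 | intermediate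
7 | orcinol (5-methylbenzene-1,3-diol) | Cc1cc(O)cc(O)c1 | starting material
8 | 1,3-bis(benzyloxy)-5-methylbenzene | Cc1cc(OCc2ccccc2)cc(OCc2ccccc2)c1 | intermediate
9 | 1,5-bis(benzyloxy)-2-bromo-3-methylbenzene | Cc1cc(OCc2ccccc2)cc(OCc2ccccc2)c1Br | intermediate
10 | [2,4-bis(benzyloxy)-6-methylphenyl]lithium | [Li]c1c(C)cc(OCc2ccccc2)cc1OCc1ccccc1 | intermediate
11 | [2,4-bis(benzyloxy)-6-methylphenyl][3-bromo-6-(2-hydroxyethyl)-2-methoxyphenyl]methanone | COc1c(Br)ccc(CCO)c1C(=O)c1c(C)cc(OCc2ccccc2)cc1OCc1ccccc1 | intermediate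
12 | [2,4-bis(benzyloxy)-6-methylphenyl][3-bromo-6-(2-(tert-butyldimethylsilyloxy)ethyl)-2-methoxyphenyl]methanone | COc1c(Br)ccc(CCO[Si](C)(C)C(C)(C)C)c1C(=O)c1c(C)cc(OCc2ccccc2)cc1OCc1ccccc1 | intermediate
13 | chromium hexacarbonyl | O=C=[Cr](=C=O)(=C=O)(=C=O)(=C=O)=C=O | starting material
14 | [3-(2,4-bis(benzyloxy)-6-methylbenzoyl)-4-(2-(tert-butyldimethylsilyloxy)ethyl)-2-methoxyphenyl]lithium | COc1c([Li])ccc(CCO[Si](C)(C)C(C)(C)C)c1C(=O)c1c(C)cc(OCc2ccccc2)cc1OCc1ccccc1 | intermediate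
15 | lithium pentacarbonyl[3-(2,4-bis(benzyloxy)-6-methylbenzoyl)-4-(2-(tert-butyldimethylsilyloxy)ethyl)-2-methoxybenzoyl]chromate | [Li+].[O-]C(=[Cr](=C=O)(=C=O)(=C=O)(=C=O)=C=O)c1ccc(CCO[Si](C)(C)C(C)(C)C)c(C(=O)c2c(C)cc(OCc3ccccc3)cc2OCc2ccccc2)c1OC | intermediate
16 | pentacarbonyl{methoxy[3-(2,4-bis(benzyloxy)-6-methylbenzoyl)-4-(2-(tert-butyldimethylsilyloxy)ethyl)-2-methoxyphenyl]methylidene}chromium | COC(=[Cr](=C=O)(=C=O)(=C=O)(=C=O)=C=O)c1ccc(CCO[Si](C)(C)C(C)(C)C)c(C(=O)c2c(C)cc(OCc3ccccc3)cc2OCc2ccccc2)c1OC | intermediate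
17 | ethoxyacetylene | C#COCC | starting material
18 | tricarbonylchromium complex of naphthol 19 (Cr bound η6 to the new ring; written as separate fragments) | CCOc1cc(OC)c2c(OC)c(C(=O)c3c(C)cc(OCc4ccccc4)cc3OCc3ccccc3)c(CCO[Si](C)(C)C(C)(C)C)cc2c1O.O=C=[Cr](=C=O)=C=O | intermediate
19 | [2,4-bis(benzyloxy)-6-methylphenyl][7-(2-(tert-butyldimethylsilyloxy)ethyl)-2-ethoxy-1-hydroxy-4,5-dimethoxynaphthalen-6-yl]methanone | CCOc1cc(OC)c2c(OC)c(C(=O)c3c(C)cc(OCc4ccccc4)cc3OCc3ccccc3)c(CCO[Si](C)(C)C(C)(C)C)cc2c1O | intermediate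
20 | [2,4-bis(benzyloxy)-6-methylphenyl][7-(2-(tert-butyldimethylsilyloxy)ethyl)-2-ethoxy-1,4,5-trimethoxynaphthalen-6-yl]methanone | CCOc1cc(OC)c2c(OC)c(C(=O)c3c(C)cc(OCc4ccccc4)cc3OCc3ccccc3)c(CCO[Si](C)(C)C(C)(C)C)cc2c1OC | intermediate
21 | [2,4-bis(benzyloxy)-6-methylphenyl][2-ethoxy-7-(2-hydroxyethyl)-1,4,5-trimethoxynaphthalen-6-yl]methanone | CCOc1cc(OC)c2c(OC)c(C(=O)c3c(C)cc(OCc4ccccc4)cc3OCc3ccccc3)c(CCO)cc2c1OC | intermediate
22 | [2,4-bis(benzyloxy)-6-methylphenyl][2-ethoxy-1,4,5-trimethoxy-7-(2-oxoethyl)naphthalen-6-yl]methanone | CCOc1cc(OC)c2c(OC)c(C(=O)c3c(C)cc(OCc4ccccc4)cc3OCc3ccccc3)c(CC=O)cc2c1OC | intermediate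
23 | 2,2,6-trimethyl-4H-1,3-dioxin-4-one | CC1=CC(=O)OC(C)(C)O1 | starting material
24 | 2,2-dimethyl-4-methylidene-6-(trimethylsilyloxy)-4H-1,3-dioxine | C=C1C=C(O[Si](C)(C)C)OC(C)(C)O1 | intermediate
25 | 6-{3-[6-(2,4-bis(benzyloxy)-6-methylbenzoyl)-2-ethoxy-1,4,5-trimethoxynaphthalen-7-yl]-2-hydroxypropyl}-2,2-dimethyl-4H-1,3-dioxin-4-one (racemic) | CCOc1cc(OC)c2c(OC)c(C(=O)c3c(C)cc(OCc4ccccc4)cc3OCc3ccccc3)c(CC(O)CC3=CC(=O)OC(C)(C)O3)cc2c1OC | intermediate
26 | 6-[2,4-bis(benzyloxy)-6-methylbenzoyl]-7-[3-(2,2-dimethyl-4-oxo-4H-1,3-dioxin-6-yl)-2-hydroxypropyl]-2-ethoxy-5-methoxynaphthalene-1,4-dione (racemic) | CCOC1=CC(=O)c2c(OC)c(C(=O)c3c(C)cc(OCc4ccccc4)cc3OCc3ccccc3)c(CC(O)CC3=CC(=O)OC(C)(C)O3)cc2C1=O | intermediate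
27 | 6-[2,4-bis(benzyloxy)-6-methylbenzoyl]-7-[3-(2,2-dimethyl-4-oxo-4H-1,3-dioxin-6-yl)-2-oxopropyl]-2-ethoxy-5-methoxynaphthalene-1,4-dione | CCOC1=CC(=O)c2c(OC)c(C(=O)c3c(C)cc(OCc4ccccc4)cc3OCc3ccccc3)c(CC(=O)CC3=CC(=O)OC(C)(C)O3)cc2C1=O | intermediate
28 | 6-[6-(2,4-bis(benzyloxy)-6-methylbenzoyl)-2-ethoxy-5-methoxy-1,4-dioxo-1,4-dihydronaphthalen-7-yl]-3,5-dioxohex-1-en-1-one (acylketene) | CCOC1=CC(=O)c2c(OC)c(C(=O)c3c(C)cc(OCc4ccccc4)cc3OCc3ccccc3)c(CC(=O)CC(=O)C=C=O)cc2C1=O | intermediate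
29 | 6-[2,4-bis(benzyloxy)-6-methylbenzoyl]-2-ethoxy-7-[(4-hydroxy-2-oxo-2H-pyran-6-yl)methyl]-5-methoxynaphthalene-1,4-dione | CCOC1=CC(=O)c2c(OC)c(C(=O)c3c(C)cc(OCc4ccccc4)cc3OCc3ccccc3)c(Cc3cc(O)cc(=O)o3)cc2C1=O | intermediate
30 | 6-[2,4-bis(benzyloxy)-6-methylbenzoyl]-2-hydroxy-7-[(4-hydroxy-2-oxo-2H-pyran-6-yl)methyl]-5-methoxynaphthalene-1,4-dione | OC1=CC(=O)c2c(OC)c(C(=O)c3c(C)cc(OCc4ccccc4)cc3OCc3ccccc3)c(Cc3cc(O)cc(=O)o3)cc2C1=O | intermediate
31 | 6-(2,4-dihydroxy-6-methylbenzoyl)-2,5-dihydroxy-7-[(4-hydroxy-2-oxo-2H-pyran-6-yl)methyl]naphthalene-1,4-dione (CNP0158797.0; achiral) | Cc1cc(O)cc(O)c1C(=O)c1c(Cc2cc(O)cc(=O)o2)cc2c(c1O)C(=O)C=C(O)C2=O | target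

**Step count**

Total: 20 steps. Longest linear sequence: 17 steps (steps 1–4, 7–13, 15–20).

**Steps most likely to fail, with fallbacks**

1. Step 10. After alkyne insertion the ethoxy-stabilised vinylcarbene may not take up CO, so the reaction may stop at an alkenyl(ethoxy)carbene complex, divert to a cyclobutenone, or oligomerise the ynol ether. The fallback sets out from 16 and uses a terminal alkyne of the established class. Benzannulation of 16 with 3,3-diethoxyprop-1-yne (THF, 55 °C, then air) should give [2,4-bis(benzyloxy)-6-methylphenyl][7-(2-(tert-butyldimethylsilyloxy)ethyl)-2-(diethoxymethyl)-1-hydroxy-4,5-dimethoxynaphthalen-6-yl]methanone F1. Methylation (MeI, K2CO3, DMF) gives the 1,4,5-trimethoxy acetal F2, and PPTS in wet acetone gives the 2-carbaldehyde F3. Baeyer–Villiger oxidation with mCPBA (Dakin type, the electron-rich aryl group migrating) gives the aryl formate F4, and K2CO3 in MeOH gives the 2-naphthol F5. O-Ethylation (EtI, K2CO3, DMF) returns to the route at 20.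

2. Step 9. Butyllithium or the aryllithium may attack the diaryl ketone or transfer an electron to it during halogen–lithium exchange, and uptake of Cr(CO)6 by the aryllithium may be slow. The fallback sets out from 12 and avoids organolithium reagents. Palladium-catalysed methoxycarbonylation (Pd(OAc)2, Xantphos, CO, MeOH, Et3N, 70 °C) should give methyl 3-(2,4-bis(benzyloxy)-6-methylbenzoyl)-4-(2-(tert-butyldimethylsilyloxy)ethyl)-2-methoxybenzoate F6. Saponification (LiOH, THF/MeOH/H2O) gives the benzoic acid F7, and 1-chloro-N,N,2-trimethylprop-1-en-1-amine under neutral conditions gives the benzoyl chloride F8. Reduction of 13 with potassium graphite gives dipotassium pentacarbonylchromate F9, which is acylated by F8 at −78 °C to the potassium acylchromate F10. O-Methylation with MeOTf returns to the route at 16.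

3. Step 7. Addition of the doubly ortho-substituted aryllithium to the hindered lactone carbonyl may be slow, so that halogen–metal scrambling with the aryl bromide of 6 or simple protonation of 10 takes over. The fallback sets out from 6 and replaces acyl substitution by aldehyde addition and oxidation. DIBAL-H (CH2Cl2, −78 °C) should give the lactol 7-bromo-8-methoxy-3,4-dihydro-1H-isochromen-1-ol F11. Addition of 2.2 equivalents of 10 to its open hydroxy aldehyde form gives the diol [2,4-bis(benzyloxy)-6-methylphenyl][3-bromo-6-(2-hydroxyethyl)-2-methoxyphenyl]methanol F12. Selective silylation of the primary alcohol (TBSCl, imidazole) gives the carbinol silyl ether F13, and Dess–Martin oxidation of the diaryl carbinol returns to the route at 12.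

**Further compounds**

F1 | step 10 | [2,4-bis(benzyloxy)-6-methylphenyl][7-(2-(tert-butyldimethylsilyloxy)ethyl)-2-(diethoxymethyl)-1-hydroxy-4,5-dimethoxynaphthalen-6-yl]methanone | CCOC(OCC)c1cc(OC)c2c(OC)c(C(=O)c3c(C)cc(OCc4ccccc4)cc3OCc3ccccc3)c(CCO[Si](C)(C)C(C)(C)C)cc2c1O
F2 | step 10 | [2,4-bis(benzyloxy)-6-methylphenyl][7-(2-(tert-butyldimethylsilyloxy)ethyl)-2-(diethoxymethyl)-1,4,5-trimethoxynaphthalen-6-yl]methanone | CCOC(OCC)c1cc(OC)c2c(OC)c(C(=O)c3c(C)cc(OCc4ccccc4)cc3OCc3ccccc3)c(CCO[Si](C)(C)C(C)(C)C)cc2c1OC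
F3 | step 10 | 6-[2,4-bis(benzyloxy)-6-methylbenzoyl]-7-(2-(tert-butyldimethylsilyloxy)ethyl)-1,4,5-trimethoxynaphthalene-2-carbaldehyde | O=Cc1cc(OC)c2c(OC)c(C(=O)c3c(C)cc(OCc4ccccc4)cc3OCc3ccccc3)c(CCO[Si](C)(C)C(C)(C)C)cc2c1OC
F4 | step 10 | 6-[2,4-bis(benzyloxy)-6-methylbenzoyl]-7-(2-(tert-butyldimethylsilyloxy)ethyl)-1,4,5-trimethoxynaphthalen-2-yl formate | O=COc1cc(OC)c2c(OC)c(C(=O)c3c(C)cc(OCc4ccccc4)cc3OCc3ccccc3)c(CCO[Si](C)(C)C(C)(C)C)cc2c1OC
F5 | step 10 | [2,4-bis(benzyloxy)-6-methylphenyl][7-(2-(tert-butyldimethylsilyloxy)ethyl)-2-hydroxy-1,4,5-trimethoxynaphthalen-6-yl]methanone | Oc1cc(OC)c2c(OC)c(C(=O)c3c(C)cc(OCc4ccccc4)cc3OCc3ccccc3)c(CCO[Si](C)(C)C(C)(C)C)cc2c1OC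
F6 | step 9 | methyl 3-(2,4-bis(benzyloxy)-6-methylbenzoyl)-4-(2-(tert-butyldimethylsilyloxy)ethyl)-2-methoxybenzoate | COC(=O)c1ccc(CCO[Si](C)(C)C(C)(C)C)c(C(=O)c2c(C)cc(OCc3ccccc3)cc2OCc2ccccc2)c1OC
F7 | step 9 | 3-(2,4-bis(benzyloxy)-6-methylbenzoyl)-4-(2-(tert-butyldimethylsilyloxy)ethyl)-2-methoxybenzoic acid | OC(=O)c1ccc(CCO[Si](C)(C)C(C)(C)C)c(C(=O)c2c(C)cc(OCc3ccccc3)cc2OCc2ccccc2)c1OC
F8 | step 9 | 3-(2,4-bis(benzyloxy)-6-methylbenzoyl)-4-(2-(tert-butyldimethylsilyloxy)ethyl)-2-methoxybenzoyl chloride | ClC(=O)c1ccc(CCO[Si](C)(C)C(C)(C)C)c(C(=O)c2c(C)cc(OCc3ccccc3)cc2OCc2ccccc2)c1OC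
F9 | step 9 | dipotassium pentacarbonylchromate | [K+].[K+].O=C=[Cr-2](=C=O)(=C=O)(=C=O)=C=O
F10 | step 9 | potassium pentacarbonyl[3-(2,4-bis(benzyloxy)-6-methylbenzoyl)-4-(2-(tert-butyldimethylsilyloxy)ethyl)-2-methoxybenzoyl]chromate | [K+].[O-]C(=[Cr](=C=O)(=C=O)(=C=O)(=C=O)=C=O)c1ccc(CCO[Si](C)(C)C(C)(C)C)c(C(=O)c2c(C)cc(OCc3ccccc3)cc2OCc2ccccc2)c1OC
F11 | step 7 | 7-bromo-8-methoxy-3,4-dihydro-1H-isochromen-1-ol (racemic) | COc1c(Br)ccc2CCOC(O)c12
F12 | step 7 | [2,4-bis(benzyloxy)-6-methylphenyl][3-bromo-6-(2-hydroxyethyl)-2-methoxyphenyl]methanol (racemic) | COc1c(Br)ccc(CCO)c1C(O)c1c(C)cc(OCc2ccccc2)cc1OCc1ccccc1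
F13 | step 7 | [2,4-bis(benzyloxy)-6-methylphenyl][3-bromo-6-(2-(tert-butyldimethylsilyloxy)ethyl)-2-methoxyphenyl]methanol (racemic) | COc1c(Br)ccc(CCO[Si](C)(C)C(C)(C)C)c1C(O)c1c(C)cc(OCc2ccccc2)cc1OCc1ccccc1
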